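The data were generated by integration with made-up constants, noise included.

4 questions stand on this flask, and the last two turn on one number.

- dusk: substrate 1 M; catalyst 0.7 mol%; run made earlier
- flask: substrate 1.0 M; catalyst 0.47 mol%; time 12 min

dusk run (percent of the substrate charged)

| time / min | isomer of the product A / % | target / % |
|---|---|---|
| 0.417 | 7 | 76 |
| 1.33 | 3 | 95 |
| 2.50 | 1 | 98 |
| 4.00 | 2 | 96 |

(readings scatter by 1.5 percentage points)

- a reading or a percentage of target counts all its forms, free or not
- no earlier run changes the charge of catalyst; that part of a forecast is a guess

- ratio of isomer of the product A to target at 1.2 s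
- ratio of isomer of the product A to target at 25 s
- ratio of isomer of the product A to target at 12 min
- which of isomer of the product A and target there is more of at 12 min

Two chemists read the dusk run. Drain holds that the isomer of the product A is simply consumed: it falls from 7% to 3% of the charge between 0.417 min and 1.33 min, a half-life of 0.747 min. If rate follows catalyst, which is a guess, that half-life stretches to 1.11 min in the flask, and the dusk state of 1.33 min arrives there at 1.98 min. Drain's ratio at 12 min is therefore 6.14 × 10⁻⁵.

Floor holds that the ratio stops falling, and defines the plateau ratio, isomer over target with the last three dusk readings summed: 0.0208, give or take 0.00899 from the scatter, so it stands clear of zero. Drain's curve gives 0.252% at 4.00 min, where the reading is 2%; that gap of 1.7 percentage points is close to the scatter of 1.5 points, so the dispute stays open.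

I side with Floor, the thermodynamic end of kinetic against thermodynamic control. The reckoned arrival at 1.98 min comes well before 12 min, so I commit to 0.0208 for the flask at 12 min, with target ahead. On the same clock, 25 s in the flask equals 0.280 min of dusk, earlier than the first reading, so I give no figure for the two early ratios.

The forecast gives 0.5, 0.14 and 0.017, with target ahead, and says “the system should be equilibrated, with target far ahead”.

The flask gives 0.0205, 0.0757 and 0.0219, with target ahead at 96.9% against 2.12%. The last ratio lies within the error of the plateau ratio, so Floor stands.

    substrate + catalyst ⇌ target + catalyst, rate k1*[substrate]*[catalyst] forward; the back reaction follows from the equilibrium constant (K = 1.68, k = 9.68 M⁻¹ s⁻¹)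
    target + catalyst ⇌ isomer of the product A + catalyst, rate k2*[catalyst]*[target] forward; the back reaction follows from the equilibrium constant (K = 1.63, k = 6.43 M⁻¹ s⁻¹)
    isomer of the product A ⇌ isomer of the product B (K = 0.0806, k = 0.0110 s⁻¹)
    isomer of the product B + catalyst ⇌ substrate + catalyst, rate k4*[catalyst]*[isomer of the product B] forward; the back reaction follows from the equilibrium constant (k = 4.54 M⁻¹ s⁻¹)
    crystals ⇌ target, rate k5*(cs5 - [target]) while solid is left; crystals form when [target] > cs5 (solubility = 13.0 mM, k = 3.48 s⁻¹)

In the flask, substrate passed into target with half of that turnover done by 0.237 min, while crystals reached 89.4% at 1.20 min and the isomer of the product A peaked at 5.68% at 0.729 min. Drain's region is the flask's way down from that peak, where the isomer of the product A does fall, from 4.97% at 1.20 min to 2.14% at 6.00 min; later the flask shows it at 2.12% as late as 120 min.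

A neighbour flask with 0.12 mol% of catalyst is reckoned, on the same guessed clock, to reach the dusk state of 1.33 min at 7.76 min, before 12 min, so the plateau ratio gives 0.0208 there. Computed, that neighbour shows 0.0260, within the error.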